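The east and west runs carry the same equivalents of partner and reagent as the flask and differ from it in starting concentration.

| setting | east | west | flask |
|---|---|---|---|
| starting material | 0.034 M | 0.075 M | 0.050 M |
| partner | 1.5 equiv | 1.5 equiv | 1.50 equiv |
| reagent | 4 equiv | 4 equiv | 4.00 equiv |
| remark | run made earlier | run made earlier |  |
| time |  |  | 6.0 min |

- east (time / min: target / %, crystals / %): 0.667: 24.1, 16.1; 1.33: 46.0, 38.8; 2.00: 60.7, 55.1; 3.00: 74.7, 71.1; 4.00: 83.0, 79.3
- west (time / min: target / %, crystals / %): 0.333: 27.8, 14.1; 0.833: 58.0, 48.2; 1.50: 79.9, 74.6; 2.50: 89.9, 89.0; 4.00: 90.7, 89.1

(standard deviation of a reading: 0.3 percentage points)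

- for target the crystals are counted in
- as a solid, counted per litre of solution: crystals
- steps under discussion: crystals <-> target; open intermediate + second intermediate -> target; starting material + reagent -> open intermediate; target -> over-reaction product; reagent + partner -> second intermediate

1. the target and crystals together standing at 6.0 min, as a percentage of the starting material charged
2. concentration of target in solution at 6.0 min, in percent of saturation

Read on the clock of a second-order step, the two runs nearly overlap: the east run at 2.00 min has 0.0680 M·min of concentration times time and reads 60.7 % target, while the west run at 0.833 min has 0.0625 M·min and reads 58.0 %. For the flask at the asked time the same product comes to 0.300 M·min, and this reach, starting concentration times elapsed time, carries the reckoning here. The crossing stands in the west run, which has climbed to 89.9 % at a reach of 0.188 M·min and gains 0.8 percentage points after that, up to its last reading.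

Below that reach the west readings are still climbing, so the opposite outcome, a flask still climbing at the asked time, looks on this clock like a reach under the crossing, but the flask stands 1.60 times above it, level with the last west reading. The reckoning therefore takes the west reading of 90.7 % as its upper mark for the flask, which has 2.00 min longer on the clock for any loss that runs by time and not by reach.

The forecast gives 90 % (from 87.5 % to 92.5 %) and 101 % of saturation (from 92 % to 115 %), holding that “feed roughly balances over-reaction drain”.

    crystals ⇌ target, rate k1*(cs1 - [target]) while solid is left; crystals form when [target] > cs1 (solubility = 0.580 mM, k = 0.0961 s⁻¹)
    open intermediate + second intermediate → target (k = 2.97 M⁻¹ s⁻¹)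
    starting material + reagent → open intermediate (k = 1.66 M⁻¹ s⁻¹)
    target → over-reaction product (k = 0.00854 s⁻¹)
    reagent + partner → second intermediate (k = 0.0689 M⁻¹ s⁻¹)

The flask gives 88.7 % of target and crystals, with the solution at 92.0 % of saturation. Its open intermediate stands at 0 % at the asked time, against 4.53 % at 3.00 min, when the reach of the flask was 0.150 M·min. The neighbour charged with 0.020 M of starting material gets to a reach of 0.120 M·min in the same time, less than the crossing, and it ends with 10.7 % open intermediate and 74.4 % of target and crystals.

The data are simulated with made-up constants; scatter was added.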